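**Plan**

- The target is a (2S)-5,7-dihydroxyflavanone whose ring B (3',5'-dimethoxy) carries at O4' a threo (7''R,8''R) 1-(4-hydroxyphenyl)propane-1,3-diol unit bound through C8'' (C7'' benzylic carbinol, C9'' CH2OH).
- Retrosynthesis: with C4 taken back to a protected alcohol, ring C is cut at O1–C8a; the open chain is then cut at C3–C4 (aldol), C1'–C2 (aryl acylation), C7''–C8'' (auxiliary aldol) and O4'–CH2 (ether alkylation).
- The O1–C8a cut is open because O1 is an aryl ether oxygen lying between the aromatic carbon C8a of ring A and the benzylic carbinol carbon C2, so C2 can be fixed as a free alcohol and ring C closed from the arene side without touching it.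
- Forward: the side chain is built on 4-bromo-2,6-dimethoxyphenol, its bromide becomes the acetyl group, an aldol to the ring A aldehyde joins C3–C4, the ketone is reduced, ring C closes, and C4 oxidation plus deprotection finish.
- Stereochemistry: C7''/C8'' come from a boron syn-aldol directed by (S)-4-benzyl-2-oxazolidinone; C2 comes from an (R)-oxazaborolidine–borane reduction; C4 is carried as an epimer mixture and ends as the carbonyl.

Key step: step 12

Remark: the silyloxy/hydroxy carbon that becomes C4 is a mixture of both configurations in 18–22 (SMILES leave it undefined); "ArB" in names stands for 4-{[(4R,5R)-4-[4-(benzyloxy)phenyl]-2,2-dimethyl-1,3-dioxan-5-yl]oxy}-3,5-dimethoxyphenyl.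

**Route**

Step 1
Reactants: 1 5-bromoresorcinol
Product: 2 1,3-bis(benzyloxy)-5-bromobenzene
Conditions: BnBr, K2CO3, DMF, rt to 60 °C
Reagents that add atoms: benzyl bromide, BrCc1ccccc1
Why: Williamson ether synthesis: both phenoxides of 1 are alkylated by the reactive benzylic bromide, giving ethers that should survive all later base, hydride and palladium steps and fall off by hydrogenolysis at the end.

Step 2
Reactants: 2 1,3-bis(benzyloxy)-5-bromobenzene
Product: 3 2-bromo-4,6-bis(benzyloxy)benzaldehyde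
Conditions: POCl3, DMF, 0 to 60 °C; then ice-water
Reagents that add atoms: N,N-dimethylformamide, CN(C)C=O; water, O
Why: Vilsmeier–Haack formylation: the chloroiminium ion should attack the ring position ortho to one benzyloxy group and para to the other (the site between the two ethers is more crowded), the known outcome for 1-bromo-3,5-dialkoxybenzenes, and water hydrolyses the iminium salt to the aldehyde.

Step 3
Reactants: 4 4-bromo-2,6-dimethoxyphenol
Product: 6 (4-bromo-2,6-dimethoxyphenoxy)acetic acid, via ethyl ester 5 (not isolated)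
Conditions: BrCH2CO2Et, K2CO3, acetone, reflux; then NaOH, MeOH/H2O, rt; HCl to pH 2
Reagents that add atoms: ethyl bromoacetate, CCOC(=O)CBr; sodium hydroxide, [Na+].[OH-]
Why: Williamson alkylation of the acidic, di-ortho-substituted phenol with an unhindered alpha-bromo ester followed by saponification gives the aryloxyacetic acid without any substitution at a stereogenic carbon.

Step 4
Reactants: 6 (4-bromo-2,6-dimethoxyphenoxy)acetic acid; 7 (S)-4-benzyl-2-oxazolidinone
Product: 9 (S)-4-benzyl-3-[(4-bromo-2,6-dimethoxyphenoxy)acetyl]oxazolidin-2-one, via mixed pivalic anhydride 8 (not isolated)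
Conditions: t-BuCOCl, Et3N, THF, -20 °C; then 7, LiCl, -20 °C to rt
Reagents that add atoms: none
Why: N-acylation of the oxazolidinone through a mixed pivalic anhydride under LiCl/Et3N activation, the nitrogen attacking the less hindered aryloxyacetyl carbonyl.

Step 5
Reactants: 9 (S)-4-benzyl-3-[(4-bromo-2,6-dimethoxyphenoxy)acetyl]oxazolidin-2-one; 10 4-(benzyloxy)benzaldehyde
Product: 12 (S)-4-benzyl-3-[(2S,3R)-3-[4-(benzyloxy)phenyl]-2-(4-bromo-2,6-dimethoxyphenoxy)-3-hydroxypropanoyl]oxazolidin-2-one, via dibutylboron enolate 11 (not isolated)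
Conditions: Bu2BOTf, i-Pr2NEt, CH2Cl2, -78 to 0 °C; 10, -78 to 0 °C; then pH 7 buffer, MeOH, 30% H2O2, 0 °C
Reagents that add atoms: none
Why: Evans syn-aldol reaction: soft enolisation gives the Z-boron enolate, whose chair Zimmerman–Traxler transition state fixes the 2,3-syn (threo) relationship while the benzyl group of the (S)-auxiliary shields one enolate face, so C8'' and C7'' are set together as (2S,3R).

Step 6
Reactants: 12 syn-aldol imide
Product: 13 (1R,2R)-1-[4-(benzyloxy)phenyl]-2-(4-bromo-2,6-dimethoxyphenoxy)propane-1,3-diol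
Conditions: LiBH4, THF, H2O (1 equiv), 0 °C
Reagents that add atoms: none
Why: Reductive cleavage of the N-acyl oxazolidinone: hydride attacks the exocyclic imide carbonyl and reduces it to the primary alcohol C9'', releasing the auxiliary and leaving both stereocentres and the aryl bromide untouched.

Step 7
Reactants: 13 (1R,2R)-diol
Product: 14 (4R,5R)-4-[4-(benzyloxy)phenyl]-5-(4-bromo-2,6-dimethoxyphenoxy)-2,2-dimethyl-1,3-dioxane
Conditions: 2,2-dimethoxypropane, pyridinium p-toluenesulfonate (cat.), acetone, rt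
Reagents that add atoms: 2,2-dimethoxypropane, COC(C)(C)OC
Why: Acid-catalysed transacetalisation (acetonide formation) ties the 1,3-diol into a 1,3-dioxane that is inert to organolithium, enolate, borane, palladium, fluoride and oxidant and is orthogonal to the later silyl ether.

Step 8
Reactants: 14 bromoaryl acetonide
Product: 16 1-[4-{[(4R,5R)-4-[4-(benzyloxy)phenyl]-2,2-dimethyl-1,3-dioxan-5-yl]oxy}-3,5-dimethoxyphenyl]ethanone (ArB–COCH3), via aryllithium 15 (not isolated)
Conditions: n-BuLi, THF, -78 °C; then MeC(O)N(OMe)Me, -78 to 0 °C; H2O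
Reagents that add atoms: N-methoxy-N-methylacetamide, CON(C)C(C)=O
Why: Bromine–lithium exchange followed by Weinreb ketone synthesis: the aryllithium adds once to the N-methoxy-N-methylamide because the chelated tetrahedral adduct collapses only on work-up, giving the methyl ketone whose carbonyl carbon becomes C2.

Step 9
Reactants: 16 methyl ketone ArB–COCH3; 3 2-bromo-4,6-bis(benzyloxy)benzaldehyde
Product: 18 3-[2-bromo-4,6-bis(benzyloxy)phenyl]-3-hydroxy-1-(ArB)propan-1-one (both C3 epimers), via lithium enolate 17 (not isolated)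
Conditions: LiN(i-Pr)2, THF, -78 °C; then 3, -78 °C; AcOH quench at -78 °C
Reagents that add atoms: none
Why: Directed aldol addition: the kinetic lithium enolate of the methyl ketone adds to the non-enolisable aldehyde to form C3–C4, the new carbinol centre arising as both epimers, which is harmless because it is oxidised later.

Step 10
Reactants: 18 beta-hydroxy ketone
Product: 19 3-[2-bromo-4,6-bis(benzyloxy)phenyl]-3-(tert-butyldimethylsilyloxy)-1-(ArB)propan-1-one (both C3 epimers)
Conditions: t-BuMe2SiOTf, 2,6-lutidine, CH2Cl2, -78 to 0 °C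
Reagents that add atoms: tert-butyldimethylsilyl trifluoromethanesulfonate, CC(C)(C)[Si](C)(C)OS(=O)(=O)C(F)(F)F
Why: O-silylation with a silyl triflate and a hindered pyridine base converts the crowded benzylic alcohol into a tert-butyldimethylsilyl ether, which blocks retro-aldol and dehydration and keeps this oxygen away from palladium in step 12.

Step 11
Reactants: 19 beta-silyloxy ketone
Product: 20 (1S)-3-[2-bromo-4,6-bis(benzyloxy)phenyl]-3-(tert-butyldimethylsilyloxy)-1-(ArB)propan-1-ol (both C3 epimers)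
Conditions: (R)-2-methyl-CBS-oxazaborolidine [(R)-1-methyl-3,3-diphenyl-tetrahydro-1H,3H-pyrrolo[1,2-c][1,3,2]oxazaborole] (0.2 equiv), BH3·SMe2, THF, -20 °C; MeOH quench
Reagents that add atoms: none
Why: Corey–Bakshi–Shibata reduction: the (R)-oxazaborolidine–borane complex binds the ketone with the aryl group as the large and the CH2 branch as the small substituent and delivers hydride to the Re face, setting C2 as (S) under catalyst control for both epimers at the silyloxy carbon.

Step 12
Reactants: 20 (1S)-bromoaryl diol mono-silyl ether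
Product: 21 (2S)-5,7-bis(benzyloxy)-4-(tert-butyldimethylsilyloxy)-2-(ArB)chroman (protected 4-silyloxyflavan, both C4 epimers)
Conditions: Pd(OAc)2 (5 mol%), 2-(di-tert-butylphosphino)-1,1'-binaphthyl (6 mol%), Cs2CO3, toluene, 70 °C
Reagents that add atoms: none
Why: Pd(OAc)2 is reduced in the flask to a zerovalent palladium–phosphine complex that inserts into the C8a–Br bond of ring A; carbonate then deprotonates the C2 hydroxyl, which displaces bromide on divalent palladium to give a seven-membered aryl(alkoxo)palladium chelate, and C–O reductive elimination forms O1–C8a. The closest known reaction is the intramolecular Buchwald–Hartwig-type etherification of secondary alcohols with aryl bromides, the established entry to 2-substituted chromans. Ring C closes as a six-membered pyran by exo delivery of the tethered oxygen to the metalated arene carbon, that is, by ring-forming reductive elimination and not by an ionic cyclisation. No stereocentre is created: the C2–O bond is never broken, so the (S) configuration from step 11 is carried over and the C4 epimer mixture passes through unchanged. The step needs reductive elimination to outrun beta-hydride elimination of the benzylic alkoxide, which the bulky electron-rich di-tert-butyl biaryl phosphine should secure, and it needs a single reacting alcohol and halide, which the silyl ether at C4 and the lone C8a–Br provide.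

Step 13
Reactants: 21 protected 4-silyloxyflavan
Product: 22 (2S)-5,7-bis(benzyloxy)-2-(ArB)chroman-4-ol (both C4 epimers)
Conditions: Bu4NF, THF, rt
Reagents that add atoms: none
Why: Fluoride-mediated desilylation cleaves the only silyl ether present, whereas the acetonide and the benzyl ethers do not react with fluoride, and the non-acidic medium avoids ionisation of the acid-sensitive flavan-4-ol.

Step 14
Reactants: 22 flavan-4-ol
Product: 23 (2S)-5,7-bis(benzyloxy)-2-(ArB)chroman-4-one
Conditions: Dess–Martin periodinane, CH2Cl2, 0 °C to rt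
Reagents that add atoms: none
Why: Dess–Martin oxidation of the secondary benzylic alcohol converges both C4 epimers on one flavanone under non-basic conditions, so C2 cannot epimerise by ring opening to the chalcone.

Step 15
Reactants: 23 flavanone acetonide
Product: 24 (2S)-5,7-bis(benzyloxy)-2-[4-{[(1R,2R)-1-[4-(benzyloxy)phenyl]-1,3-dihydroxypropan-2-yl]oxy}-3,5-dimethoxyphenyl]chroman-4-one
Conditions: AcOH/THF/H2O (3:1:1), 40 °C
Reagents that add atoms: none
Why: Acid-catalysed acetal hydrolysis in dilute aqueous acetic acid frees the C7''/C9'' diol while the flavanone, which is configurationally labile mainly to base, and the benzyl ethers remain intact.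

Step 16
Reactants: 24 tri-O-benzyl flavanone diol
Product: 25 CNP0263993.1, (2S)-5,7-dihydroxy-2-[4-{[(1R,2R)-1,3-dihydroxy-1-(4-hydroxyphenyl)propan-2-yl]oxy}-3,5-dimethoxyphenyl]chroman-4-one
Conditions: H2 (1 atm), Pd/C (10% palladium on carbon), EtOAc/MeOH, rt
Reagents that add atoms: none
Why: Catalytic hydrogenolysis cleaves the three aryl benzyl ethers under neutral conditions, which avoid base-induced racemisation of the 5-hydroxyflavanone and normally spare unactivated benzylic alcohols and the flavanone C2–O1 bond.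

**Compound list**

1 | 5-bromoresorcinol | Oc1cc(O)cc(Br)c1 | starting material
2 | 1,3-bis(benzyloxy)-5-bromobenzene | Brc1cc(OCc2ccccc2)cc(OCc2ccccc2)c1 | intermediate
3 | 2-bromo-4,6-bis(benzyloxy)benzaldehyde | O=Cc1c(Br)cc(OCc2ccccc2)cc1OCc1ccccc1 | intermediate
4 | 4-bromo-2,6-dimethoxyphenol | COc1cc(Br)cc(OC)c1O | starting material
5 | ethyl (4-bromo-2,6-dimethoxyphenoxy)acetate (not isolated) | CCOC(=O)COc1c(OC)cc(Br)cc1OC | intermediate
6 | (4-bromo-2,6-dimethoxyphenoxy)acetic acid | OC(=O)COc1c(OC)cc(Br)cc1OC | intermediate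
7 | (S)-4-benzyl-2-oxazolidinone | O=C1OC[C@H](Cc2ccccc2)N1 | starting material
8 | (4-bromo-2,6-dimethoxyphenoxy)acetic pivalic anhydride (not isolated) | CC(C)(C)C(=O)OC(=O)COc1c(OC)cc(Br)cc1OC | intermediate
9 | (S)-4-benzyl-3-[(4-bromo-2,6-dimethoxyphenoxy)acetyl]oxazolidin-2-one | O=C(COc1c(OC)cc(Br)cc1OC)N1C(=O)OC[C@@H]1Cc1ccccc1 | intermediate
10 | 4-(benzyloxy)benzaldehyde | O=Cc1ccc(OCc2ccccc2)cc1 | starting material
11 | dibutylboron (Z)-enolate of 9 (not isolated) | CCCCB(CCCC)O/C(=C\Oc1c(OC)cc(Br)cc1OC)N1C(=O)OC[C@@H]1Cc1ccccc1 | intermediate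
12 | (S)-4-benzyl-3-[(2S,3R)-3-[4-(benzyloxy)phenyl]-2-(4-bromo-2,6-dimethoxyphenoxy)-3-hydroxypropanoyl]oxazolidin-2-one | COc1cc(Br)cc(OC)c1O[C@H](C(=O)N1C(=O)OC[C@@H]1Cc1ccccc1)[C@H](O)c1ccc(OCc2ccccc2)cc1 | intermediate
13 | (1R,2R)-1-[4-(benzyloxy)phenyl]-2-(4-bromo-2,6-dimethoxyphenoxy)propane-1,3-diol | COc1cc(Br)cc(OC)c1O[C@H](CO)[C@H](O)c1ccc(OCc2ccccc2)cc1 | intermediate
14 | (4R,5R)-4-[4-(benzyloxy)phenyl]-5-(4-bromo-2,6-dimethoxyphenoxy)-2,2-dimethyl-1,3-dioxane | COc1cc(Br)cc(OC)c1O[C@@H]1COC(C)(C)O[C@@H]1c1ccc(OCc2ccccc2)cc1 | intermediate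
15 | aryllithium from 14, lithium in place of bromine (not isolated) | [Li]c1cc(OC)c(O[C@@H]2COC(C)(C)O[C@@H]2c2ccc(OCc3ccccc3)cc2)c(OC)c1 | intermediate
16 | 1-[4-{[(4R,5R)-4-[4-(benzyloxy)phenyl]-2,2-dimethyl-1,3-dioxan-5-yl]oxy}-3,5-dimethoxyphenyl]ethanone | CC(=O)c1cc(OC)c(O[C@@H]2COC(C)(C)O[C@@H]2c2ccc(OCc3ccccc3)cc2)c(OC)c1 | intermediate
17 | lithium enolate of 16 (not isolated) | [Li]OC(=C)c1cc(OC)c(O[C@@H]2COC(C)(C)O[C@@H]2c2ccc(OCc3ccccc3)cc2)c(OC)c1 | intermediate
18 | 3-[2-bromo-4,6-bis(benzyloxy)phenyl]-3-hydroxy-1-(ArB)propan-1-one, both C3 epimers | COc1cc(C(=O)CC(O)c2c(Br)cc(OCc3ccccc3)cc2OCc2ccccc2)cc(OC)c1O[C@@H]1COC(C)(C)O[C@@H]1c1ccc(OCc2ccccc2)cc1 | intermediate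
19 | 3-[2-bromo-4,6-bis(benzyloxy)phenyl]-3-(tert-butyldimethylsilyloxy)-1-(ArB)propan-1-one, both C3 epimers | COc1cc(C(=O)CC(O[Si](C)(C)C(C)(C)C)c2c(Br)cc(OCc3ccccc3)cc2OCc2ccccc2)cc(OC)c1O[C@@H]1COC(C)(C)O[C@@H]1c1ccc(OCc2ccccc2)cc1 | intermediate
20 | (1S)-3-[2-bromo-4,6-bis(benzyloxy)phenyl]-3-(tert-butyldimethylsilyloxy)-1-(ArB)propan-1-ol, both C3 epimers | COc1cc([C@@H](O)CC(O[Si](C)(C)C(C)(C)C)c2c(Br)cc(OCc3ccccc3)cc2OCc2ccccc2)cc(OC)c1O[C@@H]1COC(C)(C)O[C@@H]1c1ccc(OCc2ccccc2)cc1 | intermediate
21 | (2S)-5,7-bis(benzyloxy)-4-(tert-butyldimethylsilyloxy)-2-(ArB)chroman, both C4 epimers | COc1cc([C@@H]2CC(O[Si](C)(C)C(C)(C)C)c3c(OCc4ccccc4)cc(OCc4ccccc4)cc3O2)cc(OC)c1O[C@@H]1COC(C)(C)O[C@@H]1c1ccc(OCc2ccccc2)cc1 | intermediate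
22 | (2S)-5,7-bis(benzyloxy)-2-(ArB)chroman-4-ol, both C4 epimers | COc1cc([C@@H]2CC(O)c3c(OCc4ccccc4)cc(OCc4ccccc4)cc3O2)cc(OC)c1O[C@@H]1COC(C)(C)O[C@@H]1c1ccc(OCc2ccccc2)cc1 | intermediate
23 | (2S)-5,7-bis(benzyloxy)-2-(ArB)chroman-4-one | COc1cc([C@@H]2CC(=O)c3c(OCc4ccccc4)cc(OCc4ccccc4)cc3O2)cc(OC)c1O[C@@H]1COC(C)(C)O[C@@H]1c1ccc(OCc2ccccc2)cc1 | intermediate
24 | (2S)-5,7-bis(benzyloxy)-2-[4-{[(1R,2R)-1-[4-(benzyloxy)phenyl]-1,3-dihydroxypropan-2-yl]oxy}-3,5-dimethoxyphenyl]chroman-4-one | COc1cc([C@@H]2CC(=O)c3c(OCc4ccccc4)cc(OCc4ccccc4)cc3O2)cc(OC)c1O[C@H](CO)[C@H](O)c1ccc(OCc2ccccc2)cc1 | intermediate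
25 | CNP0263993.1, (2S)-5,7-dihydroxy-2-[4-{[(1R,2R)-1,3-dihydroxy-1-(4-hydroxyphenyl)propan-2-yl]oxy}-3,5-dimethoxyphenyl]chroman-4-one | COc1cc([C@@H]2CC(=O)c3c(O)cc(O)cc3O2)cc(OC)c1O[C@H](CO)[C@H](O)c1ccc(O)cc1 | target

**Step count**

Total step count: 16. Longest linear sequence: 14 steps (steps 3 to 16, from 4 to 25); steps 1 and 2 form the ring A branch that joins in step 9.

**Steps most likely to fail**

Step 12. Beta-hydride elimination from the arylpalladium alkoxide (oxidising C2 back to the ketone with loss of bromine) may outrun C–O reductive elimination at the hindered, electron-rich arene. The fallback sets out from 19 and comes back at 21, closing ring C at O1–C2 instead. Ketone 19 is reduced with the enantiomeric (S)-oxazaborolidine and BH3·SMe2 to the C1 epimer of 20, the (1R)-alcohol F1. Miyaura borylation (B2pin2, PdCl2(dppf), KOAc, dioxane, 80 °C) should turn the C8a–Br bond into the pinacol boronate F2. Oxidation with NaBO3·4H2O in THF/H2O should give the phenol F3. An intramolecular Mitsunobu etherification (PPh3, diisopropyl azodicarboxylate, THF, 0 °C) would then join the phenol oxygen to C2 with inversion, arriving at the (2S)-flavan 21.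

Step 9. Addition to the di-ortho-substituted, electron-rich aldehyde may be reversible (retro-aldol on warming), or the aldolate may dehydrate to the chalcone. The fallback sets out from 16 and comes back at 18. Ketone 16 is converted (LiN(i-Pr)2, Me3SiCl, THF, -78 °C) into its trimethylsilyl enol ether F4. In a Mukaiyama aldol addition, F4 is combined with aldehyde 3 under BF3·OEt2 in CH2Cl2 at -78 °C, where the Lewis acid activates the aldehyde and no basic aldolate is present; aqueous work-up should give 18.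

Step 11. Hydride transfer may discriminate the ketone faces poorly, because the silyloxy stereocentre of one epimer can oppose the catalyst and the CH2 branch is bulky. The fallback sets out from 19 and comes back at 20. It is a Noyori asymmetric transfer hydrogenation with RuCl(p-cymene)[(S,S)-TsDPEN] and HCO2H/Et3N in CH2Cl2 at rt, whose bifunctional outer-sphere hydride transfer is governed by the aryl group alone and should likewise give the (1S)-alcohol; no new compound arises (F0).

**Further compounds**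

F1 | step 12 | (1R)-3-[2-bromo-4,6-bis(benzyloxy)phenyl]-3-(tert-butyldimethylsilyloxy)-1-(ArB)propan-1-ol, both C3 epimers | COc1cc([C@H](O)CC(O[Si](C)(C)C(C)(C)C)c2c(Br)cc(OCc3ccccc3)cc2OCc2ccccc2)cc(OC)c1O[C@@H]1COC(C)(C)O[C@@H]1c1ccc(OCc2ccccc2)cc1
F2 | step 12 | (1R)-3-[2,4-bis(benzyloxy)-6-(4,4,5,5-tetramethyl-1,3,2-dioxaborolan-2-yl)phenyl]-3-(tert-butyldimethylsilyloxy)-1-(ArB)propan-1-ol | COc1cc([C@H](O)CC(O[Si](C)(C)C(C)(C)C)c2c(B3OC(C)(C)C(C)(C)O3)cc(OCc3ccccc3)cc2OCc2ccccc2)cc(OC)c1O[C@@H]1COC(C)(C)O[C@@H]1c1ccc(OCc2ccccc2)cc1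
F3 | step 12 | (1R)-3-[2,4-bis(benzyloxy)-6-hydroxyphenyl]-3-(tert-butyldimethylsilyloxy)-1-(ArB)propan-1-ol | COc1cc([C@H](O)CC(O[Si](C)(C)C(C)(C)C)c2c(O)cc(OCc3ccccc3)cc2OCc2ccccc2)cc(OC)c1O[C@@H]1COC(C)(C)O[C@@H]1c1ccc(OCc2ccccc2)cc1
F4 | step 9 | trimethylsilyl enol ether of 16, 1-(ArB)-1-(trimethylsilyloxy)ethene | C=C(O[Si](C)(C)C)c1cc(OC)c(O[C@@H]2COC(C)(C)O[C@@H]2c2ccc(OCc3ccccc3)cc2)c(OC)c1
F0 | step 11 | none | none
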